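**Plan**
- Retrosynthetic cuts: the MOM ether on ring B; the C6–C(quaternary) bond on ring A (aromatic Claisen of the 7-O-prenyl ether); then ring C at C4–C4a and O1–C8a, which gives a ring-A aryl iodide and a ring-B (S)-1-aryl-3-iodopropan-1-ol. The latter goes back through Br/prenyl exchange, the chromanol epoxide, an acetate aldol and a chromene to a bromocatechol aldehyde.
- Enabling feature: ring C is fused to ring A at the neighbouring arene carbons C8a (bears O1) and C4a (bears the C4 methylene), and C8 next to C8a is C–H. An aryl iodide at C8a with a free C4a–H can therefore take up the whole O1–C2–C3–C4 chain, offered as a 1,3-iodohydrin, by palladium/norbornene ipso/ortho difunctionalisation.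
- Forward order: ring B is given; its pyran ring arises first (propargyl Claisen), then the C2–C3–C4 chain, the chromanol, the prenyl group and the iodide. Ring A is given (3-iodophenol); ring C closes in the key step; the 1,1-dimethylallyl group on ring A comes last.
- Stereochemistry: C2 (S) comes from an (S)-HYTRA acetate aldol and is kept with retention because its C–O bond is never broken. The chromanol carbon (S) comes from (S,S)-Jacobsen–Katsuki epoxidation of the chromene and hydride opening at the benzylic carbon.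
- Helpers: OTIPS on ring A (protects O7 and shields C8–H in the key step) and MOM on ring B; both are taken off in the last three steps.

Key step: step 10

Assumption: compounds 1, 8 and 14 are taken as purchasable, and the bridgehead-methyl norbornene used as mediator in step 10 (not incorporated into the product) is taken as available.

**Step 1**
Reactants: 1 2-bromo-4,5-dihydroxybenzaldehyde; 2 3-chloro-3-methylbut-1-yne
Product: 3 2-bromo-5-hydroxy-4-[(2-methylbut-3-yn-2-yl)oxy]benzaldehyde
Conditions: CuCl2 (1 mol %), DBU (1.05 equiv), MeCN, 0 °C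
Reagents that add atoms: 3-chloro-3-methylbut-1-yne, C#CC(C)(C)Cl
Why: Copper-catalysed propargylic etherification of a phenol with a tertiary propargylic chloride; the 4-OH, para to the formyl group, is the more acidic phenol and with one equivalent of base should be the one alkylated.

**Step 2**
Reactants: 3 2-bromo-5-hydroxy-4-[(2-methylbut-3-yn-2-yl)oxy]benzaldehyde; 4 chloromethyl methyl ether
Product: 5 2-bromo-5-(methoxymethoxy)-4-[(2-methylbut-3-yn-2-yl)oxy]benzaldehyde
Conditions: MOMCl, iPr2NEt, CH2Cl2, 0 °C → rt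
Reagents that add atoms: chloromethyl methyl ether, COCCl
Why: Standard MOM protection of the remaining phenol, giving an ether that should survive heat, base, hydride and palladium catalysis.

**Step 3**
Reactants: 5 2-bromo-5-(methoxymethoxy)-4-[(2-methylbut-3-yn-2-yl)oxy]benzaldehyde
Product: 7 5-bromo-8-(methoxymethoxy)-2,2-dimethyl-2H-chromene-6-carbaldehyde, via allenylphenol 6 (not isolated)
Conditions: PhNEt2, 190 °C
Reagents that add atoms: none
Why: Aryl propargyl ether Claisen rearrangement to the only free ortho carbon, then 1,5-hydrogen shift and oxa-6π electrocyclisation, the usual thermal route to 2,2-dimethyl-2H-chromenes.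

**Step 4**
Reactants: 7 5-bromo-8-(methoxymethoxy)-2,2-dimethyl-2H-chromene-6-carbaldehyde; 8 (S)-2-hydroxy-1,2,2-triphenylethyl acetate ((S)-HYTRA)
Product: 10 (S)-2-hydroxy-1,2,2-triphenylethyl (3S)-3-[5-bromo-8-(methoxymethoxy)-2,2-dimethyl-2H-chromen-6-yl]-3-hydroxypropanoate, via dilithium enolate 9 (not isolated)
Conditions: 8 (1.1 equiv), LiN(iPr)2 (2.2 equiv), THF, −78 → 0 °C; then 7, THF/2-methylbutane, −115 °C; aq NH4Cl; crystallisation
Reagents that add atoms: (S)-2-hydroxy-1,2,2-triphenylethyl acetate, CC(=O)O[C@@H](c1ccccc1)C(O)(c1ccccc1)c1ccccc1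
Why: Auxiliary-controlled acetate aldol addition in which the doubly deprotonated (S)-HYTRA ester should add to the Si face of the aldehyde and set the (S)-carbinol (the later C2), the minor diastereomer being removable by crystallisation.

**Step 5**
Reactants: 10 (S)-2-hydroxy-1,2,2-triphenylethyl (3S)-3-[5-bromo-8-(methoxymethoxy)-2,2-dimethyl-2H-chromen-6-yl]-3-hydroxypropanoate; 11 sodium hypochlorite
Product: 12 (S)-2-hydroxy-1,2,2-triphenylethyl (3S)-3-[(3S,4S)-5-bromo-3,4-epoxy-8-(methoxymethoxy)-2,2-dimethylchroman-6-yl]-3-hydroxypropanoate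
Conditions: (S,S)-N,N'-bis(3,5-di-tert-butylsalicylidene)-1,2-cyclohexanediaminomanganese chloride (4 mol %), NaOCl (aq, pH 11.3), 4-phenylpyridine N-oxide, CH2Cl2, 0 °C
Reagents that add atoms: sodium hypochlorite, [Na+].[O-]Cl
Why: Jacobsen–Katsuki epoxidation of a cis-disubstituted conjugated chromene olefin, in which the (S,S) complex of trivalent manganese should deliver oxygen to the face that gives the (3S,4S)-epoxide under catalyst control.

**Step 6**
Reactants: 12 (S)-2-hydroxy-1,2,2-triphenylethyl (3S)-3-[(3S,4S)-5-bromo-3,4-epoxy-8-(methoxymethoxy)-2,2-dimethylchroman-6-yl]-3-hydroxypropanoate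
Product: 13 (1S)-1-[(3S)-5-bromo-3-hydroxy-8-(methoxymethoxy)-2,2-dimethylchroman-6-yl]propane-1,3-diol
Conditions: LiAlH4 (excess), THF, 0 °C → rt; aq potassium sodium tartrate
Reagents that add atoms: none
Why: Hydride should open the epoxide by SN2 attack at the benzylic C4 (C3 is neopentyl next to the gem-dimethyl carbon), leaving the (S)-C3–O bond untouched, and in the same operation reduce the ester to the primary alcohol with release of the auxiliary diol.

**Step 7**
Reactants: 13 (1S)-1-[(3S)-5-bromo-3-hydroxy-8-(methoxymethoxy)-2,2-dimethylchroman-6-yl]propane-1,3-diol; 14 tributyl(3-methylbut-2-en-1-yl)stannane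
Product: 15 (1S)-1-[(3S)-3-hydroxy-8-(methoxymethoxy)-2,2-dimethyl-5-(3-methylbut-2-en-1-yl)chroman-6-yl]propane-1,3-diol
Conditions: Pd(PPh3)4 (10 mol %), CsF, DMF, 100 °C
Reagents that add atoms: tributyl(3-methylbut-2-en-1-yl)stannane, CCCC[Sn](CCCC)(CCCC)CC=C(C)C
Why: Stille coupling of an aryl bromide with an allylic stannane tolerates free hydroxyl groups, and the linear prenyl isomer is expected because reductive elimination from the primary σ-allyl palladium is favoured with PPh3.

**Step 8**
Reactants: 15 (1S)-1-[(3S)-3-hydroxy-8-(methoxymethoxy)-2,2-dimethyl-5-(3-methylbut-2-en-1-yl)chroman-6-yl]propane-1,3-diol; 16 iodine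
Product: 17 (3S)-6-[(1S)-1-hydroxy-3-iodopropyl]-8-(methoxymethoxy)-2,2-dimethyl-5-(3-methylbut-2-en-1-yl)chroman-3-ol
Conditions: PPh3, I2, imidazole (pre-mixed), CH2Cl2, 0 °C
Reagents that add atoms: iodine, II
Why: Appel-type iodination should pick the unhindered primary alcohol over the benzylic and the neopentyl secondary alcohols, and pre-forming the phosphonium iodide keeps free iodine away from the prenyl olefin.

**Step 9**
Reactants: 18 3-iodophenol; 19 chlorotriisopropylsilane
Product: 20 (3-iodophenoxy)triisopropylsilane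
Conditions: TIPSCl, imidazole, DMF, rt
Reagents that add atoms: chlorotriisopropylsilane, CC(C)[Si](Cl)(C(C)C)C(C)C
Why: Standard silylation of a phenol, giving a bulky silyl ether that protects O7 and later shields the neighbouring C8–H.

**Step 10**
Reactants: 17 (3S)-6-[(1S)-1-hydroxy-3-iodopropyl]-8-(methoxymethoxy)-2,2-dimethyl-5-(3-methylbut-2-en-1-yl)chroman-3-ol; 20 (3-iodophenoxy)triisopropylsilane
Product: 21 (3S)-8-(methoxymethoxy)-2,2-dimethyl-5-(3-methylbut-2-en-1-yl)-6-[(2S)-7-(triisopropylsilyloxy)chroman-2-yl]chroman-3-ol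
Conditions: 20 (1.5 equiv), Pd(OAc)2 (10 mol %), XPhos (20 mol %), 1-methylbicyclo[2.2.1]hept-2-ene (1 equiv), Cs2CO3 (3 equiv), 1,4-dioxane, 100 °C
Reagents that add atoms: none
Why: Proposed new method: zerovalent palladium adds to the C–I bond of 20, the norbornene inserts and the aryl norbornyl palladium metalates the free ortho C–H (the later C4a) to a five-membered palladacycle, which adds the primary C–I bond of 17 (tetravalent palladium) and reductively eliminates to forge C4–C4a; β-carbon elimination then expels the norbornene and the aryl palladium alkoxide formed from the pendant secondary alcohol closes O1–C8a by C–O reductive elimination. The closest known reaction type is the palladium/norbornene (Catellani) ortho-alkylation/ipso-etherification of aryl iodides with epoxides to 2,3-dihydrobenzofurans, together with palladium-catalysed intramolecular etherification of aryl halides with secondary alcohols to chromans; the new element is a 1,3-iodohydrin as the four-atom partner for a six-membered ring. Ring C is closed as the second bond of a formal [4+2] annulation of the O1–C2–C3–C4 chain onto C8a/C4a, by reductive elimination from a seven-membered aryl(alkoxo)palladacycle. No stereocentre is created: C2 enters as the (S)-carbinol of 17 and should keep its configuration because its C–O bond is not broken, provided C–O reductive elimination outruns β-hydride elimination of the palladium alkoxide, which the bulky biaryl phosphine favours. Site selectivity for C4a over C8 rests on the OTIPS group flanking C8–H, and mono-alkylation of the ortho-unsubstituted iodide rests on the bridgehead-methyl norbornene, which promotes norbornene extrusion after a single ortho alkylation. Chemoselectivity over direct O-arylation and Heck reaction rests on fast norbornene insertion and on the trisubstituted prenyl olefin being a poor Heck acceptor.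

**Step 11**
Reactants: 21 (3S)-8-(methoxymethoxy)-2,2-dimethyl-5-(3-methylbut-2-en-1-yl)-6-[(2S)-7-(triisopropylsilyloxy)chroman-2-yl]chroman-3-ol; 22 1-bromo-3-methylbut-2-ene
Product: 24 (3S)-8-(methoxymethoxy)-2,2-dimethyl-5-(3-methylbut-2-en-1-yl)-6-[(2S)-7-(3-methylbut-2-en-1-yloxy)chroman-2-yl]chroman-3-ol, via phenol 23 (not isolated)
Conditions: Bu4NF (1.1 equiv), THF, 0 °C; then prenyl bromide, rt
Reagents that add atoms: 1-bromo-3-methylbut-2-ene, CC(C)=CCBr
Why: Fluoride cleaves the aryl silyl ether and the tetrabutylammonium phenoxide so formed should be O-alkylated in the same pot (Williamson ether synthesis), while the hindered secondary alcohol and the MOM ether stay untouched.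

**Step 12**
Reactants: 24 (3S)-8-(methoxymethoxy)-2,2-dimethyl-5-(3-methylbut-2-en-1-yl)-6-[(2S)-7-(3-methylbut-2-en-1-yloxy)chroman-2-yl]chroman-3-ol
Product: 26 (3S)-6-[(2S)-7-hydroxy-6-(2-methylbut-3-en-2-yl)chroman-2-yl]-8-(methoxymethoxy)-2,2-dimethyl-5-(3-methylbut-2-en-1-yl)chroman-3-ol, via dienone 25 (not isolated)
Conditions: PhNEt2, 180 °C, sealed tube
Reagents that add atoms: none
Why: Aromatic Claisen rearrangement of the aryl prenyl ether gives the ortho 1,1-dimethylallyl phenol after tautomerisation of the dienone, and C6 (para to O1, next to C5–H) should be preferred over C8, which is flanked by two oxygen substituents, as is known for 1-alkyl-2-alkoxy-4-(prenyloxy)benzenes.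

**Step 13**
Reactants: 26 (3S)-6-[(2S)-7-hydroxy-6-(2-methylbut-3-en-2-yl)chroman-2-yl]-8-(methoxymethoxy)-2,2-dimethyl-5-(3-methylbut-2-en-1-yl)chroman-3-ol
Product: 27 (3S)-6-[(2S)-7-hydroxy-6-(2-methylbut-3-en-2-yl)chroman-2-yl]-2,2-dimethyl-5-(3-methylbut-2-en-1-yl)chroman-3,8-diol (CNP0323011.1)
Conditions: HCl (3 M aq), MeOH, 40 °C
Reagents that add atoms: none
Why: Acid-catalysed acetal exchange removes the aryl MOM ether under conditions that should be mild enough for the prenyl olefin, the 1,1-dimethylallyl phenol and the benzylic C2–O1 ether.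

**Compound list**
1 | 2-bromo-4,5-dihydroxybenzaldehyde | O=Cc1cc(O)c(O)cc1Br | starting material
2 | 3-chloro-3-methylbut-1-yne | C#CC(C)(C)Cl | starting material
3 | 2-bromo-5-hydroxy-4-[(2-methylbut-3-yn-2-yl)oxy]benzaldehyde | O=Cc1cc(O)c(OC(C)(C)C#C)cc1Br | intermediate
4 | chloromethyl methyl ether | COCCl | starting material
5 | 2-bromo-5-(methoxymethoxy)-4-[(2-methylbut-3-yn-2-yl)oxy]benzaldehyde | O=Cc1cc(OCOC)c(OC(C)(C)C#C)cc1Br | intermediate
6 | 2-bromo-4-hydroxy-5-(methoxymethoxy)-3-(3-methylbuta-1,2-dien-1-yl)benzaldehyde (allenylphenol, not isolated) | O=Cc1cc(OCOC)c(O)c(C=C=C(C)C)c1Br | intermediate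
7 | 5-bromo-8-(methoxymethoxy)-2,2-dimethyl-2H-chromene-6-carbaldehyde | O=Cc1cc(OCOC)c2OC(C)(C)C=Cc2c1Br | intermediate
8 | (S)-2-hydroxy-1,2,2-triphenylethyl acetate ((S)-HYTRA) | CC(=O)O[C@@H](c1ccccc1)C(O)(c1ccccc1)c1ccccc1 | starting material
9 | dilithium enolate of 8 (not isolated) | [Li+].[Li+].C=C([O-])O[C@@H](c1ccccc1)C([O-])(c1ccccc1)c1ccccc1 | intermediate
10 | (S)-2-hydroxy-1,2,2-triphenylethyl (3S)-3-[5-bromo-8-(methoxymethoxy)-2,2-dimethyl-2H-chromen-6-yl]-3-hydroxypropanoate | O=C(C[C@H](O)c1cc(OCOC)c2OC(C)(C)C=Cc2c1Br)O[C@@H](c1ccccc1)C(O)(c1ccccc1)c1ccccc1 | intermediate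
11 | sodium hypochlorite | [Na+].[O-]Cl | starting material
12 | (S)-2-hydroxy-1,2,2-triphenylethyl (3S)-3-[(3S,4S)-5-bromo-3,4-epoxy-8-(methoxymethoxy)-2,2-dimethylchroman-6-yl]-3-hydroxypropanoate | O=C(C[C@H](O)c1cc(OCOC)c2OC(C)(C)[C@H]3O[C@H]3c2c1Br)O[C@@H](c1ccccc1)C(O)(c1ccccc1)c1ccccc1 | intermediate
13 | (1S)-1-[(3S)-5-bromo-3-hydroxy-8-(methoxymethoxy)-2,2-dimethylchroman-6-yl]propane-1,3-diol | OCC[C@H](O)c1cc(OCOC)c2OC(C)(C)[C@@H](O)Cc2c1Br | intermediate
14 | tributyl(3-methylbut-2-en-1-yl)stannane | CCCC[Sn](CCCC)(CCCC)CC=C(C)C | starting material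
15 | (1S)-1-[(3S)-3-hydroxy-8-(methoxymethoxy)-2,2-dimethyl-5-(3-methylbut-2-en-1-yl)chroman-6-yl]propane-1,3-diol | OCC[C@H](O)c1cc(OCOC)c2OC(C)(C)[C@@H](O)Cc2c1CC=C(C)C | intermediate
16 | iodine | II | starting material
17 | (3S)-6-[(1S)-1-hydroxy-3-iodopropyl]-8-(methoxymethoxy)-2,2-dimethyl-5-(3-methylbut-2-en-1-yl)chroman-3-ol | ICC[C@H](O)c1cc(OCOC)c2OC(C)(C)[C@@H](O)Cc2c1CC=C(C)C | intermediate
18 | 3-iodophenol | Oc1cccc(I)c1 | starting material
19 | chlorotriisopropylsilane | CC(C)[Si](Cl)(C(C)C)C(C)C | starting material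
20 | (3-iodophenoxy)triisopropylsilane | CC(C)[Si](Oc1cccc(I)c1)(C(C)C)C(C)C | intermediate
21 | (3S)-8-(methoxymethoxy)-2,2-dimethyl-5-(3-methylbut-2-en-1-yl)-6-[(2S)-7-(triisopropylsilyloxy)chroman-2-yl]chroman-3-ol | CC(C)[Si](Oc1ccc2c(c1)O[C@H](c1cc(OCOC)c3c(c1CC=C(C)C)C[C@H](O)C(C)(C)O3)CC2)(C(C)C)C(C)C | intermediate
22 | 1-bromo-3-methylbut-2-ene | CC(C)=CCBr | starting material
23 | (3S)-6-[(2S)-7-hydroxychroman-2-yl]-8-(methoxymethoxy)-2,2-dimethyl-5-(3-methylbut-2-en-1-yl)chroman-3-ol (phenol, not isolated) | Oc1ccc2c(c1)O[C@H](c1cc(OCOC)c3c(c1CC=C(C)C)C[C@H](O)C(C)(C)O3)CC2 | intermediate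
24 | (3S)-8-(methoxymethoxy)-2,2-dimethyl-5-(3-methylbut-2-en-1-yl)-6-[(2S)-7-(3-methylbut-2-en-1-yloxy)chroman-2-yl]chroman-3-ol | CC(C)=CCOc1ccc2c(c1)O[C@H](c1cc(OCOC)c3c(c1CC=C(C)C)C[C@H](O)C(C)(C)O3)CC2 | intermediate
25 | (2S)-2-[(3S)-3-hydroxy-8-(methoxymethoxy)-2,2-dimethyl-5-(3-methylbut-2-en-1-yl)chroman-6-yl]-6-(2-methylbut-3-en-2-yl)-3,4-dihydro-2H-chromen-7(6H)-one (dienone, not isolated) | C=CC(C)(C)C1C=C2CC[C@@H](c3cc(OCOC)c4c(c3CC=C(C)C)C[C@H](O)C(C)(C)O4)OC2=CC1=O | intermediate
26 | (3S)-6-[(2S)-7-hydroxy-6-(2-methylbut-3-en-2-yl)chroman-2-yl]-8-(methoxymethoxy)-2,2-dimethyl-5-(3-methylbut-2-en-1-yl)chroman-3-ol | C=CC(C)(C)c1cc2c(cc1O)O[C@H](c1cc(OCOC)c3c(c1CC=C(C)C)C[C@H](O)C(C)(C)O3)CC2 | intermediate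
27 | (3S)-6-[(2S)-7-hydroxy-6-(2-methylbut-3-en-2-yl)chroman-2-yl]-2,2-dimethyl-5-(3-methylbut-2-en-1-yl)chroman-3,8-diol (CNP0323011.1) | C=CC(C)(C)c1cc2c(cc1O)O[C@H](c1cc(O)c3c(c1CC=C(C)C)C[C@H](O)C(C)(C)O3)CC2 | target

**Step count and risks**
Total steps: 13. Longest linear sequence: 12 steps (steps 1–8 and 10–13); step 9 is the one-step side branch.

Steps most likely to fail:

1. Step 10 (Proposed new method). Possible failures are incomplete norbornene extrusion after the single ortho alkylation (second palladation or norbornene-containing by-products), β-hydride elimination of the palladium alkoxide in place of C–O bond formation, and base-induced ring closure of the iodohydrin to an oxetane before it is used. The fallback uses known chemistry, sets out from 17 and comes back at 21. Purchased 3-bromo-4-iodophenol is silylated with 19 to (3-bromo-4-iodophenoxy)triisopropylsilane F1. A nickel-catalysed cross-electrophile coupling of the alkyl iodide 17 with the aryl iodide of F1 (NiI2, 4,4'-di-tert-butyl-2,2'-bipyridine, Zn, DMA, 60 °C), selective for C–I over C–Br, should give (3S)-6-[(1S)-3-[2-bromo-4-(triisopropylsilyloxy)phenyl]-1-hydroxypropyl]-8-(methoxymethoxy)-2,2-dimethyl-5-(3-methylbut-2-en-1-yl)chroman-3-ol F2. Palladium-catalysed intramolecular etherification of the aryl bromide with the secondary alcohol (Pd(OAc)2, 2-(di-tert-butylphosphino)-1,1'-binaphthyl, Cs2CO3, toluene, 70 °C) then closes O1–C8a with retention at C2 and returns to 21.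

2. Step 7. Possible failures are slow oxidative addition at the di-ortho-substituted, electron-rich bromide and allylic transposition during transfer of the prenyl group, which would deliver the branched isomer. The fallback sets out from 13 and comes back at 15. Stille coupling of 13 with allyltributylstannane (Pd(PPh3)4, CsF, DMF), for which no regiochemical ambiguity exists, should give (1S)-1-[(3S)-5-allyl-3-hydroxy-8-(methoxymethoxy)-2,2-dimethylchroman-6-yl]propane-1,3-diol F3. Olefin cross-metathesis of F3 with 2-methylbut-2-ene (second-generation Grubbs catalyst (H2IMes)(PCy3)Cl2Ru=CHPh, CH2Cl2, 40 °C) converts the allyl into the prenyl group and returns to 15.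

3. Step 12. Possible failures are migration to C8 in place of C6, thermal loss of the prenyl group from oxygen, and follow-up cyclisation of the 1,1-dimethylallyl phenol. The fallback avoids the rearrangement, sets out from 17 and comes back at 26. Purchased 2-bromo-5-iodophenol is silylated with 19 to (2-bromo-5-iodophenoxy)triisopropylsilane F4, which is annulated with 17 under the conditions of step 10 (the C–I bond reacting in preference to the hindered C–Br bond) to (3S)-6-[(2S)-6-bromo-7-(triisopropylsilyloxy)chroman-2-yl]-8-(methoxymethoxy)-2,2-dimethyl-5-(3-methylbut-2-en-1-yl)chroman-3-ol F5. A γ-selective (branched) Suzuki–Miyaura coupling of F5 with 3-methylbut-2-enylboronic acid pinacol ester (Pd(OAc)2, bulky biaryl phosphine, K3PO4, THF/H2O) should place the 1,1-dimethylallyl group on C6 and give (3S)-8-(methoxymethoxy)-2,2-dimethyl-6-[(2S)-6-(2-methylbut-3-en-2-yl)-7-(triisopropylsilyloxy)chroman-2-yl]-5-(3-methylbut-2-en-1-yl)chroman-3-ol F6. Cleavage of the silyl ether of F6 with Bu4NF returns to 26.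

**Further compounds**
F1 | step 10 | (3-bromo-4-iodophenoxy)triisopropylsilane | CC(C)[Si](Oc1ccc(I)c(Br)c1)(C(C)C)C(C)C
F2 | step 10 | (3S)-6-[(1S)-3-[2-bromo-4-(triisopropylsilyloxy)phenyl]-1-hydroxypropyl]-8-(methoxymethoxy)-2,2-dimethyl-5-(3-methylbut-2-en-1-yl)chroman-3-ol | CC(C)[Si](Oc1ccc(CC[C@H](O)c2cc(OCOC)c3OC(C)(C)[C@@H](O)Cc3c2CC=C(C)C)c(Br)c1)(C(C)C)C(C)C
F3 | step 7 | (1S)-1-[(3S)-5-allyl-3-hydroxy-8-(methoxymethoxy)-2,2-dimethylchroman-6-yl]propane-1,3-diol | OCC[C@H](O)c1cc(OCOC)c2OC(C)(C)[C@@H](O)Cc2c1CC=C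
F4 | step 12 | (2-bromo-5-iodophenoxy)triisopropylsilane | CC(C)[Si](Oc1cc(I)ccc1Br)(C(C)C)C(C)C
F5 | step 12 | (3S)-6-[(2S)-6-bromo-7-(triisopropylsilyloxy)chroman-2-yl]-8-(methoxymethoxy)-2,2-dimethyl-5-(3-methylbut-2-en-1-yl)chroman-3-ol | Brc1cc2c(cc1O[Si](C(C)C)(C(C)C)C(C)C)O[C@H](c1cc(OCOC)c3c(c1CC=C(C)C)C[C@H](O)C(C)(C)O3)CC2
F6 | step 12 | (3S)-8-(methoxymethoxy)-2,2-dimethyl-6-[(2S)-6-(2-methylbut-3-en-2-yl)-7-(triisopropylsilyloxy)chroman-2-yl]-5-(3-methylbut-2-en-1-yl)chroman-3-ol | C=CC(C)(C)c1cc2c(cc1O[Si](C(C)C)(C(C)C)C(C)C)O[C@H](c1cc(OCOC)c3c(c1CC=C(C)C)C[C@H](O)C(C)(C)O3)CC2
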